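**Strategy.** Numbering: ester carbon C1, methine C2, dioxane carbons C3–C6, linker C7–C8, enone ring A C9–C14 (carbonyl C11). The plan cuts the 1,2-dioxane at C4–C5, the only ring bond that touches neither an oxygen nor a stereocentre, so that C3 and C6 are set on separate fragments and joined through the O–O bond. Ring-closing metathesis of two vinyl groups then forms C4=C5 and closes the six-membered peroxide ring in one operation, without creating or disturbing a stereocentre. Its precursor is an acyclic bis-allylic dialkyl peroxide: a tertiary (6R) vinyl carbinyl peroxide made from dihydro-β-ionone, linked to a secondary (3S) vinyl carbinyl carbon that bears the C2 acrylate.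

Key step: step 12

Assumption: (DHQD)2PHAL is taken to give the 3S peroxide in step 11; should the sense of induction be opposite, the pseudoenantiomer (DHQ)2PHAL replaces it with no other change.

Remark: the acrylate is reduced before diimide is used, because diimide would also saturate it without control at C2; metal hydride conjugate reduction is avoided because the ester enolate formed would expel the β-peroxide.

Step 1
Reactants: 1 dihydro-β-ionone; 2 triethyl phosphonoacetate
Product: 3 ethyl (2E)-3-methyl-5-(2,6,6-trimethylcyclohex-1-en-1-yl)pent-2-enoate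
Conditions: NaH, THF, 0 °C → reflux; E isomer separated by chromatography
Reagents that add atoms: none
Why: Horner–Wadsworth–Emmons olefination of the methyl ketone should give mainly the E enoate (ester trans to the larger chain), and the minor Z isomer is removed by chromatography.

Step 2
Reactants: 3 ethyl (2E)-3-methyl-5-(2,6,6-trimethylcyclohex-1-en-1-yl)pent-2-enoate
Product: 4 (2E)-3-methyl-5-(2,6,6-trimethylcyclohex-1-en-1-yl)pent-2-en-1-ol
Conditions: iBu2AlH (2.5 equiv), CH2Cl2, −78 °C
Reagents that add atoms: none
Why: Hydride 1,2-reduction of the conjugated ester by iBu2AlH gives the allylic alcohol without touching either alkene or the alkene geometry.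

Step 3
Reactants: 4 (2E)-3-methyl-5-(2,6,6-trimethylcyclohex-1-en-1-yl)pent-2-en-1-ol
Product: 6 [(2S,3S)-3-methyl-3-[2-(2,6,6-trimethylcyclohex-1-en-1-yl)ethyl]oxiran-2-yl]methyl 4-nitrobenzoate, via epoxy alcohol 5 (not isolated)
Conditions: Ti(OiPr)4 (10 mol%), L-(+)-diethyl tartrate (12 mol%), t-BuOOH, 4 Å molecular sieves, CH2Cl2, −20 °C; then P(OMe)3; then 4-nitrobenzoyl chloride, Et3N, 0 °C
Reagents that add atoms: tert-butyl hydroperoxide, CC(C)(C)OO; 4-nitrobenzoyl chloride, O=C(Cl)c1ccc(cc1)[N+](=O)[O-]
Why: Katsuki–Sharpless asymmetric epoxidation with the L-(+)-tartrate titanium complex delivers oxygen to the face of the E allylic alcohol that gives the (2S,3S)-epoxide (as with geraniol), leaves the ring A alkene alone because it has no directing hydroxyl, and the in-flask acylation caps O1 so that no free 1,2-diol is present when the hydroperoxide is later ketalised.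

Step 4
Reactants: 6 [(2S,3S)-3-methyl-3-[2-(2,6,6-trimethylcyclohex-1-en-1-yl)ethyl]oxiran-2-yl]methyl 4-nitrobenzoate
Product: 7 (2S,3R)-3-hydroperoxy-2-hydroxy-3-methyl-5-(2,6,6-trimethylcyclohex-1-en-1-yl)pentyl 4-nitrobenzoate
Conditions: H2O2 (anhydrous, in Et2O, 10 equiv), H3PMo12O40 (2 mol%), Et2O, 0 °C → rt
Reagents that add atoms: hydrogen peroxide, OO
Why: Acid-catalysed perhydrolysis of a trisubstituted epoxide: H2O2 attacks the tertiary carbon, which carries the positive charge in a borderline SN2 transition state, from the side opposite the departing oxygen, so the (3S) epoxide carbon becomes the (3R) hydroperoxide carbon (the future C6) with inversion, while the electron-poor 4-nitrobenzoate is a poor neighbouring group.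

Step 5
Reactants: 7 (2S,3R)-3-hydroperoxy-2-hydroxy-3-methyl-5-(2,6,6-trimethylcyclohex-1-en-1-yl)pentyl 4-nitrobenzoate
Product: 8 (2S,3R)-2-hydroxy-3-[(2-methoxypropan-2-yl)peroxy]-3-methyl-5-(2,6,6-trimethylcyclohex-1-en-1-yl)pentyl 4-nitrobenzoate
Conditions: 2-methoxypropene (1.5 equiv), pyridinium p-toluenesulfonate (5 mol%), CH2Cl2, −20 °C
Reagents that add atoms: 2-methoxypropene, COC(C)=C
Why: Acid-catalysed addition of the hydroperoxide to the enol ether (peroxyketal formation) masks the O–O–H group, which is far more accessible than the secondary hydroxyl next to the fully substituted carbon, and any mixed ketal formed at that hydroxyl is much more acid-labile than the peroxyketal and is lost on a brief acidic methanol wash.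

Step 6
Reactants: 8 (2S,3R)-2-hydroxy-3-[(2-methoxypropan-2-yl)peroxy]-3-methyl-5-(2,6,6-trimethylcyclohex-1-en-1-yl)pentyl 4-nitrobenzoate
Product: 10 (2R)-2-[(2-methoxypropan-2-yl)peroxy]-2-methyl-4-(2,6,6-trimethylcyclohex-1-en-1-yl)butanal, via perketal diol 9 (not isolated)
Conditions: K2CO3 (0.2 equiv), MeOH, 0 °C; then NaIO4, NaHCO3, H2O, 0 °C → rt
Reagents that add atoms: none
Why: Zemplén-type transesterification frees the 1,2-diol and periodate (Malaprade) cleavage removes C1 as formaldehyde, giving an aldehyde that cannot enolise and a peroxyketal whose peroxide-bearing carbons carry no hydrogen, so Kornblum–DeLaMare fragmentation is impossible and the stereocentre is untouched.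

Step 7
Reactants: 10 (2R)-2-[(2-methoxypropan-2-yl)peroxy]-2-methyl-4-(2,6,6-trimethylcyclohex-1-en-1-yl)butanal
Product: 11 (3R)-3-[(2-methoxypropan-2-yl)peroxy]-3-methyl-5-(2,6,6-trimethylcyclohex-1-en-1-yl)pent-1-ene
Conditions: Ph3PCH3Br, KN(SiMe3)2, THF, −78 → 0 °C
Reagents that add atoms: methyltriphenylphosphonium bromide, C[P+](c1ccccc1)(c1ccccc1)c1ccccc1.[Br-]
Why: Wittig methylenation of the non-enolisable aldehyde installs the C6 vinyl group, and the peroxide survives because it is a fully substituted dialkyl peroxyketal, a group known to tolerate phosphorus ylides that would reduce a free hydroperoxide.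

Step 8
Reactants: 11 (3R)-3-[(2-methoxypropan-2-yl)peroxy]-3-methyl-5-(2,6,6-trimethylcyclohex-1-en-1-yl)pent-1-ene
Product: 12 (3R)-3-hydroperoxy-3-methyl-5-(2,6,6-trimethylcyclohex-1-en-1-yl)pent-1-ene
Conditions: AcOH/THF/H2O (4:2:1), rt
Reagents that add atoms: none
Why: Mild acetal hydrolysis of the peroxyketal releases the tertiary allylic hydroperoxide, since acetic acid is too weak to start a Hock cleavage and the quaternary stereocentre cannot epimerise.

Step 9
Reactants: 13 acrolein; 14 methyl acrylate
Product: 15 methyl 3-hydroxy-2-methylidenepent-4-enoate (racemic)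
Conditions: DABCO (20 mol%), methyl acrylate in excess as solvent, acrolein added slowly, rt
Reagents that add atoms: none
Why: Morita–Baylis–Hillman reaction: the DABCO–acrylate zwitterion adds to the aldehyde carbon of acrolein, excess acrylate and slow addition hold back acrolein self-coupling, and the racemate suffices because step 11 is enantioconvergent.

Step 10
Reactants: 15 methyl 3-hydroxy-2-methylidenepent-4-enoate
Product: 16 methyl 3-[(tert-butoxycarbonyl)oxy]-2-methylidenepent-4-enoate (racemic)
Conditions: Boc2O, DMAP (10 mol%), CH2Cl2, 0 °C → rt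
Reagents that add atoms: di-tert-butyl dicarbonate, CC(C)(C)OC(=O)OC(=O)OC(C)(C)C
Why: DMAP-catalysed O-acylation turns the secondary allylic alcohol into the tert-butyl carbonate, the standard leaving group for amine-catalysed allylic substitution of Morita–Baylis–Hillman adducts.

Step 11
Reactants: 12 (3R)-3-hydroperoxy-3-methyl-5-(2,6,6-trimethylcyclohex-1-en-1-yl)pent-1-ene; 16 methyl 3-[(tert-butoxycarbonyl)oxy]-2-methylidenepent-4-enoate (1.5 equiv)
Product: 17 methyl (3S)-2-methylidene-3-{[(3R)-3-methyl-5-(2,6,6-trimethylcyclohex-1-en-1-yl)pent-1-en-3-yl]peroxy}pent-4-enoate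
Conditions: (DHQD)2PHAL (10 mol%), toluene, rt
Reagents that add atoms: none
Why: Lewis-base-catalysed asymmetric allylic substitution of a Morita–Baylis–Hillman carbonate by a hydroperoxide (SN2′–SN2′): the quinuclidine nitrogen adds to the acrylate CH2 and expels the carbonate, which loses CO2 to give tert-butoxide that deprotonates 12, and the peroxide anion, ion-paired to the chiral ammonium, attacks C3 and releases the catalyst, so both enantiomers of 16 pass through one allyl ammonium ion and the catalyst sets C3 as S while C6 is carried in unchanged.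

Step 12
Reactants: 17 methyl (3S)-2-methylidene-3-{[(3R)-3-methyl-5-(2,6,6-trimethylcyclohex-1-en-1-yl)pent-1-en-3-yl]peroxy}pent-4-enoate
Product: 18 methyl 2-[(3S,6R)-6-methyl-6-[2-(2,6,6-trimethylcyclohex-1-en-1-yl)ethyl]-3,6-dihydro-1,2-dioxin-3-yl]prop-2-enoate
Conditions: second-generation Grubbs catalyst RuCl2(=CHPh)(H2IMes)(PCy3) (5 mol%), 1,4-benzoquinone (10 mol%), CH2Cl2 (0.005 M), 40 °C
Reagents that add atoms: none
Why: Ring-closing olefin metathesis: the ruthenium benzylidene exchanges onto the less hindered C3 vinyl group, the new alkylidene undergoes [2+2] cycloaddition with the C6 vinyl group, and the ruthenacyclobutane cycloreverts to form C4=C5 and release ethylene, which drives the reaction. The closest known reaction type is ring-closing metathesis of dialkenyl peroxides to unsaturated cyclic peroxides, in which the O–O bond survives the ruthenium carbene. The one ring formed is the six-membered 3,6-dihydro-1,2-dioxine, closed between the two terminal vinyl carbons with the peroxide already in the tether, and a ring of this size can hold only the Z alkene. No stereocentre is created: C3 (S) and C6 (R) were fixed in steps 11 and 4, and no bond to either is broken. The step needs chemoselectivity among four alkenes, and the substrate secures it because only the two monosubstituted vinyl groups engage the catalyst, the acrylate is 1,1-disubstituted and electron-poor (closure onto it from the C3 alkylidene would need a three-membered ring), and the ring A alkene is tetrasubstituted. High dilution holds back dimerisation, and benzoquinone holds back ruthenium hydride isomerisation at the doubly allylic C3–H.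

Step 13
Reactants: 18 methyl 2-[(3S,6R)-6-methyl-6-[2-(2,6,6-trimethylcyclohex-1-en-1-yl)ethyl]-3,6-dihydro-1,2-dioxin-3-yl]prop-2-enoate
Product: 19 methyl (2R)-2-[(3S,6R)-6-methyl-6-[2-(2,6,6-trimethylcyclohex-1-en-1-yl)ethyl]-3,6-dihydro-1,2-dioxin-3-yl]propanoate
Conditions: Old Yellow Enzyme 3 (OYE3), NADP+ (cat.), glucose dehydrogenase, D-glucose, KH2PO4/K2HPO4 buffer pH 7.0, DMSO (10% v/v), 30 °C
Reagents that add atoms: none
Why: Proposed new method: a flavin-dependent ene-reductase transfers hydride from FMNH2 to the acrylate CH2 while an active-site tyrosine protonates C2 on the opposite face, a near-concerted trans addition that leaves no free ester enolate to expel the β-peroxide and cannot touch the unactivated C4=C5 bond, the ring A alkene or the O–O bond; the closest known reaction type is the Old Yellow Enzyme reduction of 2-(alkoxymethyl)acrylates to (R)-configured Roche ester derivatives, whose binding mode, with the oxygen-bearing substituent in the place of C3, predicts the 2R configuration needed, but an acrylate carrying a secondary allylic peroxide has not been reduced in this way.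

Step 14
Reactants: 19 methyl (2R)-2-[(3S,6R)-6-methyl-6-[2-(2,6,6-trimethylcyclohex-1-en-1-yl)ethyl]-3,6-dihydro-1,2-dioxin-3-yl]propanoate
Product: 20 methyl (2R)-2-[(3S,6R)-6-methyl-6-[2-(2,6,6-trimethylcyclohex-1-en-1-yl)ethyl]-1,2-dioxan-3-yl]propanoate
Conditions: KO2CN=NCO2K, AcOH, CH2Cl2/MeOH, 0 °C → rt
Reagents that add atoms: none
Why: Diimide reduction: concerted syn transfer of two hydrogens from HN=NH saturates the cis C4=C5 bond without cleaving the O–O bond or touching the ester and the tetrasubstituted ring A alkene, and creates no stereocentre.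

Step 15
Reactants: 20 methyl (2R)-2-[(3S,6R)-6-methyl-6-[2-(2,6,6-trimethylcyclohex-1-en-1-yl)ethyl]-1,2-dioxan-3-yl]propanoate
Product: 21 methyl diacarnoate A, methyl (2R)-2-[(3S,6R)-6-methyl-6-[2-(2,6,6-trimethyl-3-oxocyclohex-1-en-1-yl)ethyl]-1,2-dioxan-3-yl]propanoate
Conditions: CrO3, 3,5-dimethylpyrazole, CH2Cl2, −20 °C
Reagents that add atoms: chromium trioxide, O=[Cr](=O)=O
Why: Allylic oxidation by the CrO3·3,5-dimethylpyrazole complex turns the ring CH2 at C11, the most accessible allylic position of the tetrasubstituted alkene, into the enone carbonyl, while the dialkyl peroxide is inert to hexavalent chromium and no stereocentre is touched.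

**Compound list**

1 | dihydro-β-ionone, 4-(2,6,6-trimethylcyclohex-1-en-1-yl)butan-2-one | CC(=O)CCC1=C(C)CCCC1(C)C | starting material
2 | triethyl phosphonoacetate | CCOC(=O)CP(=O)(OCC)OCC | starting material
3 | ethyl (2E)-3-methyl-5-(2,6,6-trimethylcyclohex-1-en-1-yl)pent-2-enoate | CCOC(=O)/C=C(\C)CCC1=C(C)CCCC1(C)C | intermediate
4 | (2E)-3-methyl-5-(2,6,6-trimethylcyclohex-1-en-1-yl)pent-2-en-1-ol | OC/C=C(\C)CCC1=C(C)CCCC1(C)C | intermediate
5 | [(2S,3S)-3-methyl-3-[2-(2,6,6-trimethylcyclohex-1-en-1-yl)ethyl]oxiran-2-yl]methanol (not isolated) | OC[C@@H]1O[C@@]1(C)CCC2=C(C)CCCC2(C)C | intermediate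
6 | [(2S,3S)-3-methyl-3-[2-(2,6,6-trimethylcyclohex-1-en-1-yl)ethyl]oxiran-2-yl]methyl 4-nitrobenzoate | O=C(OC[C@@H]1O[C@@]1(C)CCC2=C(C)CCCC2(C)C)c1ccc(cc1)[N+](=O)[O-] | intermediate
7 | (2S,3R)-3-hydroperoxy-2-hydroxy-3-methyl-5-(2,6,6-trimethylcyclohex-1-en-1-yl)pentyl 4-nitrobenzoate | O=C(OC[C@H](O)[C@](C)(OO)CCC2=C(C)CCCC2(C)C)c1ccc(cc1)[N+](=O)[O-] | intermediate
8 | (2S,3R)-2-hydroxy-3-[(2-methoxypropan-2-yl)peroxy]-3-methyl-5-(2,6,6-trimethylcyclohex-1-en-1-yl)pentyl 4-nitrobenzoate | O=C(OC[C@H](O)[C@](C)(OOC(C)(C)OC)CCC2=C(C)CCCC2(C)C)c1ccc(cc1)[N+](=O)[O-] | intermediate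
9 | (2S,3R)-3-[(2-methoxypropan-2-yl)peroxy]-3-methyl-5-(2,6,6-trimethylcyclohex-1-en-1-yl)pentane-1,2-diol (not isolated) | OC[C@H](O)[C@](C)(OOC(C)(C)OC)CCC1=C(C)CCCC1(C)C | intermediate
10 | (2R)-2-[(2-methoxypropan-2-yl)peroxy]-2-methyl-4-(2,6,6-trimethylcyclohex-1-en-1-yl)butanal | O=C[C@](C)(OOC(C)(C)OC)CCC1=C(C)CCCC1(C)C | intermediate
11 | (3R)-3-[(2-methoxypropan-2-yl)peroxy]-3-methyl-5-(2,6,6-trimethylcyclohex-1-en-1-yl)pent-1-ene | C=C[C@](C)(OOC(C)(C)OC)CCC1=C(C)CCCC1(C)C | intermediate
12 | (3R)-3-hydroperoxy-3-methyl-5-(2,6,6-trimethylcyclohex-1-en-1-yl)pent-1-ene | C=C[C@](C)(OO)CCC1=C(C)CCCC1(C)C | intermediate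
13 | acrolein | C=CC=O | starting material
14 | methyl acrylate | C=CC(=O)OC | starting material
15 | methyl 3-hydroxy-2-methylidenepent-4-enoate (racemic) | COC(=O)C(=C)C(O)C=C | intermediate
16 | methyl 3-[(tert-butoxycarbonyl)oxy]-2-methylidenepent-4-enoate (racemic) | COC(=O)C(=C)C(OC(=O)OC(C)(C)C)C=C | intermediate
17 | methyl (3S)-2-methylidene-3-{[(3R)-3-methyl-5-(2,6,6-trimethylcyclohex-1-en-1-yl)pent-1-en-3-yl]peroxy}pent-4-enoate | COC(=O)C(=C)[C@H](C=C)OO[C@@](C)(C=C)CCC1=C(C)CCCC1(C)C | intermediate
18 | methyl 2-[(3S,6R)-6-methyl-6-[2-(2,6,6-trimethylcyclohex-1-en-1-yl)ethyl]-3,6-dihydro-1,2-dioxin-3-yl]prop-2-enoate | COC(=O)C(=C)[C@@H]1C=C[C@@](C)(CCC2=C(C)CCCC2(C)C)OO1 | intermediate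
19 | methyl (2R)-2-[(3S,6R)-6-methyl-6-[2-(2,6,6-trimethylcyclohex-1-en-1-yl)ethyl]-3,6-dihydro-1,2-dioxin-3-yl]propanoate | COC(=O)[C@H](C)[C@@H]1C=C[C@@](C)(CCC2=C(C)CCCC2(C)C)OO1 | intermediate
20 | methyl (2R)-2-[(3S,6R)-6-methyl-6-[2-(2,6,6-trimethylcyclohex-1-en-1-yl)ethyl]-1,2-dioxan-3-yl]propanoate | COC(=O)[C@H](C)[C@@H]1CC[C@@](C)(CCC2=C(C)CCCC2(C)C)OO1 | intermediate
21 | methyl diacarnoate A, methyl (2R)-2-[(3S,6R)-6-methyl-6-[2-(2,6,6-trimethyl-3-oxocyclohex-1-en-1-yl)ethyl]-1,2-dioxan-3-yl]propanoate | COC(=O)[C@H](C)[C@@H]1CC[C@@](C)(CCC2=C(C)C(=O)CCC2(C)C)OO1 | target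

**Step count.** Total: 15 steps. Longest linear sequence: 13 steps (steps 1–8, then 11–15); steps 9–10 build the second fragment.

**Steps most likely to fail**

Step 13 (proposed new method). The enzyme may not bind a substrate this bulky and lipophilic, protonation may occur on the wrong face if the substrate binds in a flipped mode, or buffer-promoted Kornblum–DeLaMare opening of the dihydrodioxine at the activated C3–H may outrun the reduction. The fallback uses known chemistry, sets out from 18 and returns at 20. Compound 18 is treated with a larger excess of diimide (KO2CN=NCO2K, AcOH, 0 °C → rt), which by concerted hydrogen transfer should saturate both the C4=C5 bond and the acrylate without forming an enolate. C2 is then formed without reagent control, so 20 is expected together with its C2 epimer, methyl (2S)-2-[(3S,6R)-6-methyl-6-[2-(2,6,6-trimethylcyclohex-1-en-1-yl)ethyl]-1,2-dioxan-3-yl]propanoate F1. The two are diastereomers because C3 and C6 are fixed, and are separated by chromatography. Step 14 falls away and the route continues from 20 with step 15.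

Step 11. Facial selectivity at C3 may be poor when the chiral ammonium ion pair has to accommodate a bulky, chiral tertiary peroxide anion, or the anion may add at the far end of the dienyl ammonium intermediate. The fallback sets out from 12 and 16 and returns at 17. The substitution is run with achiral DABCO in place of the chiral amine, giving up catalyst control; by the same addition–elimination sequence it should give 17 and its C3 epimer, methyl (3R)-2-methylidene-3-{[(3R)-3-methyl-5-(2,6,6-trimethylcyclohex-1-en-1-yl)pent-1-en-3-yl]peroxy}pent-4-enoate F2. Because C6 is already fixed the two are diastereomers; they are separated by chromatography and 17 enters step 12.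

Step 12. Closure onto the vinyl group at the fully substituted C6 may be slow, so that the alkylidene resting at C3 dimerises by cross-metathesis or decomposes. The fallback is a relay ring-closing metathesis that sets out from 10 and returns at 18. Aldehyde 10 is olefinated with the ylide from (hex-5-en-1-yl)triphenylphosphonium bromide and KN(SiMe3)2 instead of the methylene ylide, giving the relay peroxyketal (6Z,8R)-8-[(2-methoxypropan-2-yl)peroxy]-8-methyl-10-(2,6,6-trimethylcyclohex-1-en-1-yl)deca-1,6-diene F3. Hydrolysis as in step 8 gives the hydroperoxide (6Z,8R)-8-hydroperoxy-8-methyl-10-(2,6,6-trimethylcyclohex-1-en-1-yl)deca-1,6-diene F4. Substitution on carbonate 16 as in step 11 gives the relay peroxide methyl (3S)-2-methylidene-3-{[(6Z,8R)-8-methyl-10-(2,6,6-trimethylcyclohex-1-en-1-yl)deca-1,6-dien-8-yl]peroxy}pent-4-enoate F5. With the same ruthenium catalyst the carbene loads on the unhindered terminal alkene of the tether, expels cyclopentene and is thereby placed on C5 next to the quaternary centre. From there it closes onto the accessible C3 vinyl group to give 18, where the route is rejoined.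

**Further compounds**

F1 | step 13 | methyl (2S)-2-[(3S,6R)-6-methyl-6-[2-(2,6,6-trimethylcyclohex-1-en-1-yl)ethyl]-1,2-dioxan-3-yl]propanoate | COC(=O)[C@@H](C)[C@@H]1CC[C@@](C)(CCC2=C(C)CCCC2(C)C)OO1
F2 | step 11 | methyl (3R)-2-methylidene-3-{[(3R)-3-methyl-5-(2,6,6-trimethylcyclohex-1-en-1-yl)pent-1-en-3-yl]peroxy}pent-4-enoate | COC(=O)C(=C)[C@@H](C=C)OO[C@@](C)(C=C)CCC1=C(C)CCCC1(C)C
F3 | step 12 | (6Z,8R)-8-[(2-methoxypropan-2-yl)peroxy]-8-methyl-10-(2,6,6-trimethylcyclohex-1-en-1-yl)deca-1,6-diene | C=CCCC/C=C\[C@](C)(OOC(C)(C)OC)CCC1=C(C)CCCC1(C)C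
F4 | step 12 | (6Z,8R)-8-hydroperoxy-8-methyl-10-(2,6,6-trimethylcyclohex-1-en-1-yl)deca-1,6-diene | C=CCCC/C=C\[C@](C)(OO)CCC1=C(C)CCCC1(C)C
F5 | step 12 | methyl (3S)-2-methylidene-3-{[(6Z,8R)-8-methyl-10-(2,6,6-trimethylcyclohex-1-en-1-yl)deca-1,6-dien-8-yl]peroxy}pent-4-enoate | COC(=O)C(=C)[C@H](C=C)OO[C@@](C)(/C=C\CCCC=C)CCC1=C(C)CCCC1(C)C
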